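**Plan**
- The last disconnection removes the methyl ester and the acetate. The one before it cuts the thiazole S1'–C5' bond: C5' is the only thiazole carbon that carries hydrogen and it is bonded directly to sulfur, so this cut leaves an N-[1-(pyridin-2-yl)vinyl]thioamide whose vinyl CH2 is C5'.
- Further cuts are C2'=S (amide thionation), N3'–C2' (reductive acylation of a ketoxime by the side-chain anhydride), pyridine C6–C(acetyl) (Minisci acylation) and C4''–C5'' of the heptyl chain (Grignard opening of an epoxide).
- Forward, the pyridine ring arises first, from the pyranone ring of kojic acid by exchange of the ring oxygen for nitrogen. It is then methoxylated at C4, acetylated at C6 and converted into the oxime.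
- The chain acid is joined as its anhydride, the amide is thionated, and the thiazole ring is closed in the penultimate step by anodic C–S bond formation. Hydrolysis ends the route.
- The single (S) carbinol centre comes from (S)-propylene oxide, which is opened only at its CH2 carbon; the centre is never a reacting atom afterwards.

Key step: step 13

Remark on the chemistry: 19 is drawn as the N-vinyl (enamine) tautomer, which the N–H···N(pyridine) hydrogen bond should favour; its N-thioacyl ketimine tautomer would feed the same ring closure.

**Route**

Step 1
Reactants: 1 kojic acid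
Product: 2 5-methoxy-2-(hydroxymethyl)-4H-pyran-4-one
Conditions: MeI, K2CO3, acetone, reflux
Reagents that add atoms: iodomethane, CI
Why: Williamson O-methylation, in which carbonate deprotonates only the acidic enolic 5-OH and leaves the primary alcohol untouched.

Step 2
Reactants: 2 5-methoxy-2-(hydroxymethyl)-4H-pyran-4-one
Product: 3 5-methoxy-4-oxo-4H-pyran-2-carboxylic acid
Conditions: CrO3, H2SO4, H2O, acetone, 0 °C to rt
Reagents that add atoms: water, O
Why: Jones oxidation of the primary alcohol through the aldehyde hydrate to the acid, the pyranone ring being inert to chromic acid.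

Step 3
Reactants: 3 5-methoxy-4-oxo-4H-pyran-2-carboxylic acid
Product: 4 5-methoxy-4-oxo-1,4-dihydropyridine-2-carboxylic acid (tautomer of 4-hydroxy-5-methoxypicolinic acid)
Conditions: conc. aq. NH3, sealed vessel, 90 °C; then HCl to pH 3
Reagents that add atoms: ammonia, N
Why: pyranone-to-pyridone exchange by conjugate addition of ammonia, ring opening and recyclisation with loss of water, which forms the pyridine ring.

Step 4
Reactants: 4 5-methoxy-4-oxo-1,4-dihydropyridine-2-carboxylic acid
Product: 7 methyl 4,5-dimethoxypicolinate, via 4-chloro-5-methoxypicolinoyl chloride 5 (not isolated), via methyl 4-chloro-5-methoxypicolinate 6 (not isolated)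
Conditions: SOCl2, DMF (cat.), 80 °C; evaporate; NaOMe (excess), MeOH, 0 °C to reflux
Reagents that add atoms: sodium methoxide NaOMe, [Na+].[O-]C
Why: Vilsmeier-type deoxychlorination of the 4-pyridone together with acid chloride formation, then methanolysis of the acid chloride and SNAr displacement of the 4-chloride (gamma to the ring nitrogen, activated by the ester) by methoxide.

Step 5
Reactants: 7 methyl 4,5-dimethoxypicolinate
Product: 8 methyl 6-acetyl-4,5-dimethoxypicolinate
Conditions: pyruvic acid, AgNO3 (cat.), (NH4)2S2O8, TFA, CH2Cl2/H2O, 40 °C
Reagents that add atoms: pyruvic acid, CC(=O)C(=O)O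
Why: Minisci acylation, in which the nucleophilic acetyl radical from silver-catalysed oxidative decarboxylation adds to the protonated pyridine at C6, the only free position alpha or gamma to nitrogen.

Step 6
Reactants: 8 methyl 6-acetyl-4,5-dimethoxypicolinate
Product: 9 methyl 6-[(E)-1-(hydroxyimino)ethyl]-4,5-dimethoxypicolinate
Conditions: NH2OH·HCl, NaOAc, MeOH, rt to 50 °C
Reagents that add atoms: hydroxylamine hydrochloride, Cl.NO
Why: oxime condensation, in which buffered hydroxylamine should attack the ketone much faster than the methyl ester.

Step 7
Reactants: 10 6-bromohex-1-ene; 11 (S)-propylene oxide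
Product: 13 (S)-non-8-en-2-ol, via hex-5-enylmagnesium bromide 12 (not isolated)
Conditions: Mg, THF; CuI (10 mol %), 11, THF, −30 to 0 °C; 1 M HCl
Reagents that add atoms: none
Why: copper-catalysed SN2 opening of the epoxide by the Grignard reagent at the unsubstituted carbon, so the C–O stereocentre of 11 is carried unchanged into the (S) carbinol.

Step 8
Reactants: 13 (S)-non-8-en-2-ol
Product: 14 (S)-non-8-en-2-yl acetate
Conditions: Ac2O, DMAP (cat.), pyridine, rt
Reagents that add atoms: acetic anhydride, CC(=O)OC(C)=O
Why: DMAP-catalysed O-acetylation, which shields the carbinol from the oxidant of step 9 and does not touch the stereocentre.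

Step 9
Reactants: 14 (S)-non-8-en-2-yl acetate
Product: 15 (S)-7-acetoxyoctanoic acid
Conditions: RuCl3·xH2O (cat.), NaIO4, EtOAc/MeCN/H2O, rt
Reagents that add atoms: sodium periodate NaIO4, [Na+].[O-]I(=O)(=O)=O; water, O
Why: RuO4-catalysed oxidative cleavage of the terminal alkene to the carboxylic acid with loss of the terminal carbon, the acid then being freed from neutral impurities by base extraction.

Step 10
Reactants: 15 (S)-7-acetoxyoctanoic acid (two molecules)
Product: 16 (S)-7-acetoxyoctanoic anhydride, both centres (S)
Conditions: DCC (0.5 equiv), CH2Cl2, 0 °C to rt; filter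
Reagents that add atoms: none
Why: carbodiimide-mediated dehydration of two acid molecules to the symmetric anhydride, a standard acyl activation.

Step 11
Reactants: 9 methyl 6-[(E)-1-(hydroxyimino)ethyl]-4,5-dimethoxypicolinate; 16 (S)-7-acetoxyoctanoic anhydride
Product: 18 methyl 6-{1-[(S)-7-acetoxyoctanoylamino]vinyl}-4,5-dimethoxypicolinate, via O-acyl oxime 17 (not isolated)
Conditions: PEt3, toluene, rt then reflux
Reagents that add atoms: none
Why: phosphine-mediated reductive acylation of a ketoxime, in which O-acylation, N–O cleavage by the phosphine and acyl transfer to nitrogen with tautomerisation give the N-(1-arylvinyl)amide.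

Step 12
Reactants: 18 methyl 6-{1-[(S)-7-acetoxyoctanoylamino]vinyl}-4,5-dimethoxypicolinate
Product: 19 methyl 6-{1-[(S)-7-acetoxyoctanethioylamino]vinyl}-4,5-dimethoxypicolinate
Conditions: Lawesson's reagent (0.6 equiv), THF, 50 °C
Reagents that add atoms: Lawesson's reagent, COc1ccc(cc1)P1(=S)SP(=S)(S1)c1ccc(OC)cc1
Why: thionation of a secondary amide with Lawesson's reagent through a thiaoxaphosphetane, which at this temperature should leave the two ester carbonyls alone.

Step 13
Reactants: 19 methyl 6-{1-[(S)-7-acetoxyoctanethioylamino]vinyl}-4,5-dimethoxypicolinate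
Product: 20 methyl 6-{2-[(S)-6-acetoxyheptyl]thiazol-4-yl}-4,5-dimethoxypicolinate
Conditions: TEMPO (10 mol %), n-Bu4NBF4 (0.1 M), MeCN/MeOH (9:1), graphite anode, Pt cathode, undivided cell, constant current, rt
Reagents that add atoms: none
Why: Proposed new method: TEMPO is oxidised at the anode to its oxoammonium ion, which converts the thioamide (deprotonated by methoxide formed at the cathode) into a sulfur-centred thioamidyl radical; this radical adds to the vinyl CH2 to form the S1'–C5' bond, the resulting C4' radical (flanked by the ring nitrogen and the pyridyl group) is oxidised a second time and loses the C5' proton to give the aromatic thiazole, and the protons are discharged as H2 at the cathode. The closest known reaction type is the TEMPO-mediated electrochemical dehydrogenative C–S cyclisation of N-aryl thioamides to benzothiazoles, carried over here from an arene carbon to an enamine carbon. The thiazole ring closes in a 5-endo-trig mode, which sulfur radicals tolerate because of the long C–S bonds and which leads to a captodatively stabilised radical. No stereocentre is formed, and the (S)-acetoxy centre lies five carbons away from the reacting atoms. The step needs the thioamide to be oxidised in preference to every other group and the sulfur to close onto carbon faster than it dimerises to a disulfide. The first should be secured because the thioamide is by far the most electron-rich site of 19, the second because the Z-thioamide geometry together with the N–H···N(pyridine) hydrogen bond holds the vinyl CH2 next to sulfur and mediated constant-current electrolysis keeps the radical concentration low.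

Step 14
Reactants: 20 methyl 6-{2-[(S)-6-acetoxyheptyl]thiazol-4-yl}-4,5-dimethoxypicolinate
Product: 21 6-{2-[(S)-6-hydroxyheptyl]thiazol-4-yl}-4,5-dimethoxypicolinic acid (CNP0267511.1)
Conditions: LiOH, THF/MeOH/H2O, rt; HCl to pH 3–4
Reagents that add atoms: lithium hydroxide LiOH, [Li+].[OH-]
Why: saponification of the methyl ester and the acetate by acyl–oxygen cleavage, so the carbinol C–O bond and its (S) configuration are retained.

**Compound list**

1 | kojic acid, 5-hydroxy-2-(hydroxymethyl)-4H-pyran-4-one | O=c1cc(CO)occ1O | starting material
2 | 5-methoxy-2-(hydroxymethyl)-4H-pyran-4-one | COc1coc(CO)cc1=O | intermediate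
3 | 5-methoxy-4-oxo-4H-pyran-2-carboxylic acid | COc1coc(C(=O)O)cc1=O | intermediate
4 | 5-methoxy-4-oxo-1,4-dihydropyridine-2-carboxylic acid | COc1c[nH]c(C(=O)O)cc1=O | intermediate
5 | 4-chloro-5-methoxypicolinoyl chloride (not isolated) | COc1cnc(C(=O)Cl)cc1Cl | intermediate
6 | methyl 4-chloro-5-methoxypicolinate (not isolated) | COC(=O)c1cc(Cl)c(OC)cn1 | intermediate
7 | methyl 4,5-dimethoxypicolinate | COC(=O)c1cc(OC)c(OC)cn1 | intermediate
8 | methyl 6-acetyl-4,5-dimethoxypicolinate | COC(=O)c1cc(OC)c(OC)c(C(C)=O)n1 | intermediate
9 | methyl 6-[(E)-1-(hydroxyimino)ethyl]-4,5-dimethoxypicolinate | COC(=O)c1cc(OC)c(OC)c(/C(C)=N/O)n1 | intermediate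
10 | 6-bromohex-1-ene | C=CCCCCBr | starting material
11 | (S)-propylene oxide, (S)-2-methyloxirane | C[C@H]1CO1 | starting material
12 | hex-5-enylmagnesium bromide (not isolated) | C=CCCCC[Mg]Br | intermediate
13 | (S)-non-8-en-2-ol | C=CCCCCC[C@H](C)O | intermediate
14 | (S)-non-8-en-2-yl acetate | C=CCCCCC[C@H](C)OC(C)=O | intermediate
15 | (S)-7-acetoxyoctanoic acid | OC(=O)CCCCC[C@H](C)OC(C)=O | intermediate
16 | (S)-7-acetoxyoctanoic anhydride, bis[(S)-7-acetoxyoctanoyl] oxide | CC(=O)O[C@@H](C)CCCCCC(=O)OC(=O)CCCCC[C@H](C)OC(C)=O | intermediate
17 | methyl 6-{(E)-1-[(S)-7-acetoxyoctanoyloxyimino]ethyl}-4,5-dimethoxypicolinate, the O-acyl oxime (not isolated) | COC(=O)c1cc(OC)c(OC)c(/C(C)=N/OC(=O)CCCCC[C@H](C)OC(C)=O)n1 | intermediate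
18 | methyl 6-{1-[(S)-7-acetoxyoctanoylamino]vinyl}-4,5-dimethoxypicolinate | COC(=O)c1cc(OC)c(OC)c(C(=C)NC(=O)CCCCC[C@H](C)OC(C)=O)n1 | intermediate
19 | methyl 6-{1-[(S)-7-acetoxyoctanethioylamino]vinyl}-4,5-dimethoxypicolinate | COC(=O)c1cc(OC)c(OC)c(C(=C)NC(=S)CCCCC[C@H](C)OC(C)=O)n1 | intermediate
20 | methyl 6-{2-[(S)-6-acetoxyheptyl]thiazol-4-yl}-4,5-dimethoxypicolinate | COC(=O)c1cc(OC)c(OC)c(-c2csc(CCCCC[C@H](C)OC(C)=O)n2)n1 | intermediate
21 | 6-{2-[(S)-6-hydroxyheptyl]thiazol-4-yl}-4,5-dimethoxypicolinic acid | COc1cc(C(=O)O)nc(-c2csc(CCCCC[C@H](C)O)n2)c1OC | target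

**Step count**

Total: 14 steps. Longest linear sequence: 10 steps (1 to 21 through steps 1–6 and 11–14). The chain branch (steps 7–10) is 4 steps and joins at step 11.

**Steps most likely to fail**

Step 13 (anodic ring closure). The thioamidyl radical may pair to a disulfide, or the thioenamide may be solvolysed at its N–C(vinyl) bond, faster than sulfur closes onto C5'. The fallback is the Hantzsch thiazole synthesis, which is known chemistry. It sets out from ketone 8 and anhydride 16. Ketone 8 would be brominated at the acetyl methyl group with PhNMe3Br3 in THF to give methyl 6-(bromoacetyl)-4,5-dimethoxypicolinate F1. Anhydride 16 would be opened with NH3 in THF at 0 °C to give (S)-7-acetoxyoctanamide F2, which Lawesson's reagent in THF should convert into (S)-7-acetoxyoctanethioamide F3. Condensation of F1 with F3 (NaHCO3, MeCN, 50 °C) by S-alkylation, cyclisation and loss of water should give thiazole ester 20, where the route is rejoined before step 14.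

Step 12 (thionation of the enamide). Lawesson's reagent may attack the electron-rich enamide double bond, or the vinyl thioamide may be hydrolysed back to ketone 8 during isolation. The fallback brings sulfur in as thiocyanate instead of by thionation. It sets out from oxime 9 and anhydride 16, which would be heated with KSCN and CuI (10 mol %, monovalent copper) in toluene at 120 °C. This is the known copper-catalysed three-component condensation of aryl methyl ketoximes, carboxylic anhydrides and KSCN to 2-alkyl-4-arylthiazoles, in which the oxime N–O bond serves as the internal oxidant and which passes through O-acyl oxime 17. It should give thiazole ester 20 directly, so the route is rejoined at 20 and steps 11 to 13 are bypassed.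

Step 5 (Minisci acetylation). Radical addition to the methoxy-rich pyridinium ring may stall at low conversion, or the methyl ester may be hydrolysed in the acidic aqueous phase. The fallback introduces the acetyl group by N-oxide activation and cross-coupling. It sets out from 7. Oxidation with mCPBA in CH2Cl2 should give methyl 4,5-dimethoxypicolinate N-oxide F4. POBr3 in toluene at 80 °C would brominate the only free alpha position to give methyl 6-bromo-4,5-dimethoxypicolinate F5. Stille coupling with tributyl(1-ethoxyvinyl)stannane (Pd(PPh3)4, zerovalent palladium, toluene, 100 °C) should give methyl 6-(1-ethoxyvinyl)-4,5-dimethoxypicolinate F6. Hydrolysis of the enol ether with 1 M HCl in THF at rt returns ketone 8, where the route is rejoined before step 6.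

**Further compounds**

F1 | step 13 | methyl 6-(bromoacetyl)-4,5-dimethoxypicolinate | COC(=O)c1cc(OC)c(OC)c(C(=O)CBr)n1
F2 | step 13 | (S)-7-acetoxyoctanamide | NC(=O)CCCCC[C@H](C)OC(C)=O
F3 | step 13 | (S)-7-acetoxyoctanethioamide | NC(=S)CCCCC[C@H](C)OC(C)=O
F0 | step 12 | none | none
F4 | step 5 | methyl 4,5-dimethoxypicolinate N-oxide | COC(=O)c1cc(OC)c(OC)c[n+]1[O-]
F5 | step 5 | methyl 6-bromo-4,5-dimethoxypicolinate | COC(=O)c1cc(OC)c(OC)c(Br)n1
F6 | step 5 | methyl 6-(1-ethoxyvinyl)-4,5-dimethoxypicolinate | COC(=O)c1cc(OC)c(OC)c(C(=C)OCC)n1
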